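A direct plan would make ring A first, by a Diels–Alder reaction of the 2-silyloxydiene A1 (from mesityl oxide) with the menthyl-acetal butenolide A2, and would reduce the adduct to the lactol acetal A3.
Ring B would then be grown by allylation of the lactol and a nitrile oxide cycloaddition, which after N–O cleavage and silylation would give the tris-silylated C9 ketone A4; the side chain would follow by enol triflation, vinyl coupling and hydroboration/alkyl coupling.
Its weakest steps would be these (target numbering).
(1) The cycloaddition: a diene with a fully substituted terminus and a β,β-disubstituted dienophile would join only under about 1.5 GPa, and all absolute configuration would rest on a crystallisation-resolved acetal carbon.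
(2) The lactol allylation: it would have to choose between two acetal carbons and two faces, so the C6 carbinol centre would be left to chance.
(3) The end game: a kinetic enol triflate from a hindered α-quaternary ketone with a β-silyloxy group, then two couplings, would spend three steps on the most precious material for one olefin and four carbons.

**Plan of the new route**
Cuts, in order: C12–C13 (alkyl–vinyl coupling); C4–C5 (tertiary cation onto an enol ether); C2–O and C1=C2 (hydroboration, Wittig); last the C10–CH3 bond.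
That last cut turns ring B into a benzene ring: C10 is the ipso carbon of a benzamide whose carbonyl carbon is C1, C7 the para carbon, C9/C8 (with C11–C12 and C17) the ortho/meta carbons, and the C6 oxygen a meta-methoxy group.
This 1,4-dihydroarene pattern of ring B (sp3 C10 and C7, C8=C9, C5=C6–O) is the feature that makes the key step possible: a Birch reductive methylation sets C10 and delivers the tetrasubstituted olefin and the C6 oxygen ready-made.
Ring B therefore exists first. Ring A is closed last, onto the flat dihydro ring, where the tether on C10 should reach C5 only on its own face, so the cis fusion follows from geometry; C2 is set by reagent, C6 by hydride on the convex face.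
No high-pressure cycloaddition, no choice between two acetals and no C9 ketone or enol triflate occur; the side chain is carried from the arene as a two-carbon arm and needs one coupling.

Key step: step 5

Numbering: target (labdane) numbering throughout: ring A = C1–C5, C10; ring B = C5–C10; C17 on C8; C11–C12 on C9; C13–C16 butenolide.
Assumption: with the (S)-configured auxiliary 8, a 2-alkylbenzamide is methylated on the face that gives (1S)-12; if the opposite sense were found, the enantiomeric auxiliary (also commercial) would be used and compounds 13 onward would be unchanged.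

Step 1
Reactants: 1 4-bromo-3,5-dimethylanisole
Product: 2 2-bromo-5-methoxybenzene-1,3-dicarboxylic acid
Conditions: KMnO4 (excess), pyridine/H2O, reflux; then aq. HCl
Reagents that add atoms: potassium permanganate, [K+].[O-][Mn](=O)(=O)=O
Why: Permanganate side-chain oxidation converts both benzylic methyl groups into carboxylic acids while the aryl bromide and the aryl methyl ether are inert.

Step 2
Reactants: 2 2-bromo-5-methoxybenzene-1,3-dicarboxylic acid; 3 ethylene oxide
Product: 5 7-methoxy-1-oxo-3,4-dihydro-1H-2-benzopyran-5-carboxylic acid, via hydroxy diacid 4 (not isolated)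
Conditions: MeMgCl (2.1 equiv), LiCl, THF, −20 °C; i-PrMgCl·LiCl (1.2 equiv); CuI (5 mol %), ethylene oxide (3 equiv), −20 → 23 °C; then 2 M HCl, 50 °C
Reagents that add atoms: none
Why: After deprotonation of both acids, bromine–magnesium exchange gives an aryl Grignard reagent that opens the epoxide under copper catalysis, and acid then closes the six-membered lactone onto one of the two equivalent carboxyl groups, which tells the future C1 (lactone carbonyl) apart from the future C17 (free acid) without a statistical step.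

Step 3
Reactants: 5 7-methoxy-1-oxo-3,4-dihydro-1H-2-benzopyran-5-carboxylic acid
Product: 7 7-methoxy-5-{[tri(propan-2-yl)silyloxy]methyl}-3,4-dihydro-1H-2-benzopyran-1-one, via benzylic alcohol 6 (not isolated)
Conditions: BH3·SMe2 (1.5 equiv), THF, 0 → 23 °C; MeOH; then i-Pr3SiCl, imidazole, DMF, 23 °C
Reagents that add atoms: chlorotriisopropylsilane, CC(C)[Si](Cl)(C(C)C)C(C)C
Why: Borane reduces a free carboxylic acid (through its acyloxyborane) much faster than an aryl lactone, and silylation of the resulting benzylic alcohol installs the C17 protecting group that lasts to the end.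

Step 4
Reactants: 7 7-methoxy-5-{[tri(propan-2-yl)silyloxy]methyl}-3,4-dihydro-1H-2-benzopyran-1-one; 8 (2S)-2-(methoxymethyl)pyrrolidine
Product: 10 {5-methoxy-2-[2-(triethylsilyloxy)ethyl]-3-[(triisopropylsilyloxy)methyl]phenyl}[(2S)-2-(methoxymethyl)pyrrolidin-1-yl]methanone, via hydroxy amide 9 (not isolated)
Conditions: 8 (1.3 equiv), n-BuLi, THF, −78 → 0 °C; then Et3SiCl, 0 °C
Reagents that add atoms: chlorotriethylsilane, CC[Si](Cl)(CC)CC
Why: Nucleophilic acyl substitution by the lithium amide of the auxiliary opens the lactone to the tertiary benzamide, and the C12 alkoxide set free is trapped in the same flask as its triethylsilyl ether.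

Step 5
Reactants: 10 {5-methoxy-2-[2-(triethylsilyloxy)ethyl]-3-[(triisopropylsilyloxy)methyl]phenyl}[(2S)-2-(methoxymethyl)pyrrolidin-1-yl]methanone; 11 iodomethane
Product: 12 {(1S)-5-methoxy-1-methyl-2-[2-(triethylsilyloxy)ethyl]-3-[(triisopropylsilyloxy)methyl]cyclohexa-2,5-dien-1-yl}[(2S)-2-(methoxymethyl)pyrrolidin-1-yl]methanone
Conditions: K (2.3 equiv), liquid NH3/THF, t-BuOH (1.0 equiv), −78 °C; piperylene; MeI, −78 °C; NH4Cl
Reagents that add atoms: none
Why: Two-electron reduction of the benzamide by potassium and protonation of the dianion at C7 (para to the carboxamide) by tert-butanol give a cross-conjugated amide dienolate, which iodomethane alkylates at C10; the closest known reaction type is the auxiliary-controlled Birch reductive alkylation of 2-substituted benzamides of prolinol methyl ether. No ring is closed: ring B is dearomatised, and the one operation should deliver the quaternary C10–CH3 bond, the tetrasubstituted C8=C9 olefin with C17 and C11 in place, the C7 methylene and the C6 oxygen as the regiodefined C5=C6 methyl enol ether. The new stereocentre C10 is controlled by the auxiliary: in the potassium-chelated enolate the methoxymethyl arm screens one face and the electrophile enters on the other at −78 °C, before the enolate geometry can equilibrate. The step needs 1,4-regiochemistry of reduction and retention of both C–O bonds; the carboxamide fixes ipso/para reduction, the alkyl and methoxy groups stay on sp2 carbons, and the methoxy and silyloxymethyl groups sit on the meta carbons, where the benzamide radical anion has a node, so neither should be expelled.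

Step 6
Reactants: 12 the Birch amide from step 5
Product: 13 {(1S)-5-methoxy-1-methyl-2-[2-(triethylsilyloxy)ethyl]-3-[(triisopropylsilyloxy)methyl]cyclohexa-2,5-dien-1-yl}methanol
Conditions: LiH2N·BH3 (4 equiv), THF, 0 → 23 °C; aq. NaOH
Reagents that add atoms: none
Why: Lithium amidotrihydroborate is a small, strongly nucleophilic hydride donor that reduces even α-quaternary tertiary amides with C–N cleavage to the primary alcohol (C1), while enol ether, skipped diene and silyl ethers are untouched and the auxiliary is recovered.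

Step 7
Reactants: 13 the primary alcohol from step 6
Product: 14 (1S)-5-methoxy-1-methyl-2-[2-(triethylsilyloxy)ethyl]-3-[(triisopropylsilyloxy)methyl]cyclohexa-2,5-diene-1-carbaldehyde
Conditions: SO3·pyridine, DMSO, i-Pr2NEt, CH2Cl2, 0 °C
Reagents that add atoms: none
Why: The Parikh–Doering oxidation stops at the aldehyde and is non-acidic, so the methyl enol ether survives; the aldehyde has no α-hydrogen and is used at once.

Step 8
Reactants: 15 3-methoxy-3-methylbutan-1-ol
Product: 16 1-bromo-3-methoxy-3-methylbutane
Conditions: CBr4, PPh3, CH2Cl2, 0 °C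
Reagents that add atoms: carbon tetrabromide, BrC(Br)(Br)Br
Why: Appel bromination converts the primary alcohol by SN2 displacement under neutral conditions that leave the tertiary methyl ether alone.

Step 9
Reactants: 16 1-bromo-3-methoxy-3-methylbutane; 17 triphenylphosphine
Product: 18 (3-methoxy-3-methylbutyl)triphenylphosphonium bromide
Conditions: MeCN, reflux
Reagents that add atoms: none
Why: SN2 quaternisation of triphenylphosphine by the primary bromide gives the phosphonium salt.

Step 10
Reactants: 14 the aldehyde from step 7; 18 (3-methoxy-3-methylbutyl)triphenylphosphonium bromide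
Product: 20 (3S)-1-methoxy-3-[(1Z)-4-methoxy-4-methylpent-1-en-1-yl]-3-methyl-4-[2-(triethylsilyloxy)ethyl]-5-[(triisopropylsilyloxy)methyl]cyclohexa-1,4-diene, via ylide 19 (not isolated)
Conditions: 18, KN(SiMe3)2, THF, −78 → 0 °C; then 14, −78 → 23 °C
Reagents that add atoms: none
Why: Wittig olefination with a non-stabilised, salt-free ylide passes through the kinetically favoured cis-oxaphosphetane and gives the Z-alkene C1=C2, which brings in C2, C3 and C4 with its latent tertiary cation (the methyl ether).

Step 11
Reactants: 20 the Z-alkene from step 10; 21 (+)-diisopinocampheylborane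
Product: 24 O-triethylsilyl ether of the (2R)-alcohol 23 (triethylsilyl ethers at C2 and C12), via alkylborane 22 (not isolated), via alcohol 23 (not isolated)
Conditions: 21 (1.5 equiv), THF, −25 → 0 °C; NaOH, H2O2, 0 °C; then Et3SiCl, imidazole, CH2Cl2, 23 °C
Reagents that add atoms: hydrogen peroxide, OO; chlorotriethylsilane, CC[Si](Cl)(CC)CC
Why: Asymmetric hydroboration of the cis-disubstituted alkene places boron on C2 (the carbon remote from quaternary C10) on the face chosen by the reagent, and oxidation with retention gives the (R)-carbinol (C2, S in the target), the enol ether and the tetrasubstituted olefin being too hindered for this dialkylborane; silylation then masks the C2 oxygen so that it cannot drive a fragmentation of the cation formed in the next step.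

Step 12
Reactants: 24 the bis(triethylsilyl) ether from step 11
Product: 26 (2S,5R,10S)-2-hydroxy-9-(2-hydroxyethyl)-4,4,10-trimethyl-8-[(triisopropylsilyloxy)methyl]-cis-Δ8-octalin-6-one (2α-OH; 5β-H; 10β-CH3), via silylated ketone 25 (not isolated)
Conditions: TiCl4 (2.2 equiv), 2,6-di-tert-butyl-4-methylpyridine, CH2Cl2, −78 °C; aq. NaHCO3; then AcOH/THF/H2O, 23 °C
Reagents that add atoms: water, O
Why: In this SN1 α-tert-alkylation of an enol ether (cation–olefin ring closure) TiCl4 ionises the tertiary methyl ether (the only unhindered Lewis-basic sp3 ether), C5 of the methyl enol ether captures the cation in a six-membered chair, and because ring B is a flat 1,4-diene with the tether on C10 the C4–C5 bond should form only on the face of C1, which sets C5 (R, cis fusion); hydrolysis gives the C6 ketone and acetic acid removes both triethylsilyl groups but not the triisopropylsilyl group.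

Step 13
Reactants: 26 the keto diol from step 12
Product: 27 (2S,5R,6S,10S)-9-(2-hydroxyethyl)-4,4,10-trimethyl-8-[(triisopropylsilyloxy)methyl]-cis-Δ8-octalin-2,6-diol (2α-OH; 6α-OH)
Conditions: Li(s-Bu)3BH (3.5 equiv), THF, −78 °C; NaOH, H2O2
Reagents that add atoms: none
Why: The bulky borohydride attacks the C6 carbonyl from the convex β face of the cis-fused bicycle (the face of H5, anti to the C4 quaternary carbon; the α face is blocked by C1 of ring A), which should give the axial 6α alcohol (6S) before the β,γ-unsaturated ketone can isomerise.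

Step 14
Reactants: 27 the triol from step 13
Product: 28 (2S,5R,6S,10S)-9-(2-iodoethyl)-4,4,10-trimethyl-8-[(triisopropylsilyloxy)methyl]-cis-Δ8-octalin-2,6-diol
Conditions: I2 (1.1 equiv), PPh3, imidazole, CH2Cl2/MeCN, 0 °C
Reagents that add atoms: iodine, II
Why: Appel iodination (alkoxyphosphonium salt, SN2 by iodide) is selective for the unhindered primary C12 hydroxyl over the two secondary hydroxyls.

Step 15
Reactants: 28 the iodide from step 14; 29 4-bromofuran-2(5H)-one
Product: 30 17-O-triisopropylsilyl ether of the target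
Conditions: NiBr2(MeOCH2CH2OMe) (10 mol %), 4,4′-di-tert-butyl-2,2′-bipyridine, Mn powder, NaI, DMA, 23 °C
Reagents that add atoms: none
Why: Nickel-catalysed reductive cross-electrophile coupling joins the primary alkyl iodide (through its radical) to the activated vinyl bromide and tolerates free hydroxyl groups, so C12–C13 is formed without protecting the diol.

Step 16
Reactants: 30 17-O-triisopropylsilyl ether of the target
Product: 31 (2S,5R,6S,10S)-2,6,17-trihydroxy-5β-labda-8,13-dien-15,16-olide (target)
Conditions: HF·pyridine, pyridine, THF, 0 → 23 °C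
Reagents that add atoms: none
Why: Fluoride cleaves the last silyl ether under weakly acidic conditions that harm neither the butenolide nor the allylic alcohol.

**Compound list**
1 | 4-bromo-3,5-dimethylanisole | COc1cc(C)c(Br)c(C)c1 | starting material
2 | 2-bromo-5-methoxybenzene-1,3-dicarboxylic acid | COc1cc(C(=O)O)c(Br)c(C(=O)O)c1 | intermediate
3 | ethylene oxide | C1CO1 | starting material
4 | 2-(2-hydroxyethyl)-5-methoxybenzene-1,3-dicarboxylic acid | COc1cc(C(=O)O)c(CCO)c(C(=O)O)c1 | intermediate
5 | 7-methoxy-1-oxo-3,4-dihydro-1H-2-benzopyran-5-carboxylic acid | COc1cc2c(CCOC2=O)c(C(=O)O)c1 | intermediate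
6 | 5-(hydroxymethyl)-7-methoxy-3,4-dihydro-1H-2-benzopyran-1-one | COc1cc2c(CCOC2=O)c(CO)c1 | intermediate
7 | 7-methoxy-5-{[tri(propan-2-yl)silyloxy]methyl}-3,4-dihydro-1H-2-benzopyran-1-one | COc1cc2c(CCOC2=O)c(CO[Si](C(C)C)(C(C)C)C(C)C)c1 | intermediate
8 | (2S)-2-(methoxymethyl)pyrrolidine | COC[C@@H]1CCCN1 | starting material
9 | {2-(2-hydroxyethyl)-5-methoxy-3-[(triisopropylsilyloxy)methyl]phenyl}[(2S)-2-(methoxymethyl)pyrrolidin-1-yl]methanone | COC[C@@H]1CCCN1C(=O)c1cc(OC)cc(CO[Si](C(C)C)(C(C)C)C(C)C)c1CCO | intermediate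
10 | {5-methoxy-2-[2-(triethylsilyloxy)ethyl]-3-[(triisopropylsilyloxy)methyl]phenyl}[(2S)-2-(methoxymethyl)pyrrolidin-1-yl]methanone | COC[C@@H]1CCCN1C(=O)c1cc(OC)cc(CO[Si](C(C)C)(C(C)C)C(C)C)c1CCO[Si](CC)(CC)CC | intermediate
11 | iodomethane | CI | starting material
12 | {(1S)-5-methoxy-1-methyl-2-[2-(triethylsilyloxy)ethyl]-3-[(triisopropylsilyloxy)methyl]cyclohexa-2,5-dien-1-yl}[(2S)-2-(methoxymethyl)pyrrolidin-1-yl]methanone | COC[C@@H]1CCCN1C(=O)[C@]2(C)C(CCO[Si](CC)(CC)CC)=C(CO[Si](C(C)C)(C(C)C)C(C)C)CC(OC)=C2 | intermediate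
13 | {(1S)-5-methoxy-1-methyl-2-[2-(triethylsilyloxy)ethyl]-3-[(triisopropylsilyloxy)methyl]cyclohexa-2,5-dien-1-yl}methanol | OC[C@]1(C)C(CCO[Si](CC)(CC)CC)=C(CO[Si](C(C)C)(C(C)C)C(C)C)CC(OC)=C1 | intermediate
14 | (1S)-5-methoxy-1-methyl-2-[2-(triethylsilyloxy)ethyl]-3-[(triisopropylsilyloxy)methyl]cyclohexa-2,5-diene-1-carbaldehyde | O=C[C@]1(C)C(CCO[Si](CC)(CC)CC)=C(CO[Si](C(C)C)(C(C)C)C(C)C)CC(OC)=C1 | intermediate
15 | 3-methoxy-3-methylbutan-1-ol | COC(C)(C)CCO | starting material
16 | 1-bromo-3-methoxy-3-methylbutane | COC(C)(C)CCBr | intermediate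
17 | triphenylphosphine | c1ccc(cc1)P(c1ccccc1)c1ccccc1 | starting material
18 | (3-methoxy-3-methylbutyl)triphenylphosphonium bromide | COC(C)(C)CC[P+](c1ccccc1)(c1ccccc1)c1ccccc1.[Br-] | intermediate
19 | (3-methoxy-3-methylbutylidene)triphenylphosphorane | COC(C)(C)CC=P(c1ccccc1)(c1ccccc1)c1ccccc1 | intermediate
20 | (3S)-1-methoxy-3-[(1Z)-4-methoxy-4-methylpent-1-en-1-yl]-3-methyl-4-[2-(triethylsilyloxy)ethyl]-5-[(triisopropylsilyloxy)methyl]cyclohexa-1,4-diene | COC(C)(C)C/C=C\[C@]1(C)C(CCO[Si](CC)(CC)CC)=C(CO[Si](C(C)C)(C(C)C)C(C)C)CC(OC)=C1 | intermediate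
21 | (+)-diisopinocampheylborane (from (−)-α-pinene) | [BH]([C@H]1C[C@H]2C[C@@H]([C@@H]1C)C2(C)C)[C@H]1C[C@H]2C[C@@H]([C@@H]1C)C2(C)C | starting material
22 | B-alkyldiisopinocampheylborane, boron on C2 of the chain of 20 | COC(C)(C)C[C@H](B([C@H]1C[C@H]2C[C@@H]([C@@H]1C)C2(C)C)[C@H]1C[C@H]2C[C@@H]([C@@H]1C)C2(C)C)C[C@]3(C)C(CCO[Si](CC)(CC)CC)=C(CO[Si](C(C)C)(C(C)C)C(C)C)CC(OC)=C3 | intermediate
23 | (2R)-1-{(1S)-5-methoxy-1-methyl-2-[2-(triethylsilyloxy)ethyl]-3-[(triisopropylsilyloxy)methyl]cyclohexa-2,5-dien-1-yl}-4-methoxy-4-methylpentan-2-ol | COC(C)(C)C[C@H](O)C[C@]1(C)C(CCO[Si](CC)(CC)CC)=C(CO[Si](C(C)C)(C(C)C)C(C)C)CC(OC)=C1 | intermediate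
24 | O-triethylsilyl ether of 23 | COC(C)(C)C[C@H](O[Si](CC)(CC)CC)C[C@]1(C)C(CCO[Si](CC)(CC)CC)=C(CO[Si](C(C)C)(C(C)C)C(C)C)CC(OC)=C1 | intermediate
25 | (2S,5R,10S)-2-(triethylsilyloxy)-9-[2-(triethylsilyloxy)ethyl]-4,4,10-trimethyl-8-[(triisopropylsilyloxy)methyl]-cis-Δ8-octalin-6-one | CC1(C)C[C@H](O[Si](CC)(CC)CC)C[C@]2(C)C(CCO[Si](CC)(CC)CC)=C(CO[Si](C(C)C)(C(C)C)C(C)C)CC(=O)[C@H]12 | intermediate
26 | (2S,5R,10S)-2-hydroxy-9-(2-hydroxyethyl)-4,4,10-trimethyl-8-[(triisopropylsilyloxy)methyl]-cis-Δ8-octalin-6-one | CC1(C)C[C@H](O)C[C@]2(C)C(CCO)=C(CO[Si](C(C)C)(C(C)C)C(C)C)CC(=O)[C@H]12 | intermediate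
27 | (2S,5R,6S,10S)-9-(2-hydroxyethyl)-4,4,10-trimethyl-8-[(triisopropylsilyloxy)methyl]-cis-Δ8-octalin-2,6-diol | CC1(C)C[C@H](O)C[C@]2(C)C(CCO)=C(CO[Si](C(C)C)(C(C)C)C(C)C)C[C@H](O)[C@H]12 | intermediate
28 | (2S,5R,6S,10S)-9-(2-iodoethyl)-4,4,10-trimethyl-8-[(triisopropylsilyloxy)methyl]-cis-Δ8-octalin-2,6-diol | CC1(C)C[C@H](O)C[C@]2(C)C(CCI)=C(CO[Si](C(C)C)(C(C)C)C(C)C)C[C@H](O)[C@H]12 | intermediate
29 | 4-bromofuran-2(5H)-one | O=C1C=C(Br)CO1 | starting material
30 | 17-O-triisopropylsilyl ether of the target | CC1(C)C[C@H](O)C[C@]2(C)C(CCC3=CC(=O)OC3)=C(CO[Si](C(C)C)(C(C)C)C(C)C)C[C@H](O)[C@H]12 | intermediate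
31 | (2S,5R,6S,10S)-2,6,17-trihydroxy-5β-labda-8,13-dien-15,16-olide | CC1(C)C[C@H](O)C[C@]2(C)C(CCC3=CC(=O)OC3)=C(CO)C[C@H](O)[C@H]12 | target

**Count and risks**
Total: 16 steps. Longest linear sequence: 14 steps (steps 1–7 and 10–16); steps 8 and 9 make the phosphonium salt.

Step 5. What may go wrong: low facial selectivity in the methylation, because the substituent next to the ortho chain may disturb the enolate geometry on which the auxiliary relies, or reductive loss of the benzylic silyloxy group. The fallback sets out from lactone 7 and returns at 12. Lactone 7 itself would be submitted to Birch reductive methylation (K, NH3/THF, t-BuOH, −78 °C; MeI) to give the racemic 8a-methyl dihydro lactone F1. Opening with the lithium amide of 8 should give two diastereomeric hydroxy amides that would be separated by chromatography: the (1S)-hydroxy amide F2 and the (1R)-hydroxy amide F3, which would be set aside. Silylation of F2 (Et3SiCl, imidazole) would give 12.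

Step 11. What may go wrong: sluggish hydroboration of the hindered Z-alkene by the bulky dialkylborane, with partial loss of reagent control at C2. The fallback sets out from 20 and returns at 24. Alkene 20 would be hydroborated with 9-borabicyclo[3.3.1]nonane (same regiochemistry, no facial control) and oxidised, and alcohol 23 would be separated from its C2 epimer F4. The epimer would be recycled by a Mitsunobu reaction (4-nitrobenzoic acid, PPh3, diisopropyl azodicarboxylate) to the inverted 4-nitrobenzoate F5, which K2CO3 in methanol should convert into 23. Silylation as in step 11 gives 24.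

Step 12. What may go wrong: the tertiary cation loses a proton or fragments before C5 captures it, or the allylic silyl ether ionises as well.

**Further compounds**
F1 | step 5 | racemic 7-methoxy-8a-methyl-5-[(triisopropylsilyloxy)methyl]-3,4,6,8a-tetrahydro-1H-2-benzopyran-1-one | CC12C=C(OC)CC(CO[Si](C(C)C)(C(C)C)C(C)C)=C1CCOC2=O
F2 | step 5 | {(1S)-2-(2-hydroxyethyl)-5-methoxy-1-methyl-3-[(triisopropylsilyloxy)methyl]cyclohexa-2,5-dien-1-yl}[(2S)-2-(methoxymethyl)pyrrolidin-1-yl]methanone | COC[C@@H]1CCCN1C(=O)[C@]2(C)C(CCO)=C(CO[Si](C(C)C)(C(C)C)C(C)C)CC(OC)=C2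
F3 | step 5 | {(1R)-2-(2-hydroxyethyl)-5-methoxy-1-methyl-3-[(triisopropylsilyloxy)methyl]cyclohexa-2,5-dien-1-yl}[(2S)-2-(methoxymethyl)pyrrolidin-1-yl]methanone | COC[C@@H]1CCCN1C(=O)[C@@]2(C)C(CCO)=C(CO[Si](C(C)C)(C(C)C)C(C)C)CC(OC)=C2
F4 | step 11 | (2S)-epimer of alcohol 23 | COC(C)(C)C[C@@H](O)C[C@]1(C)C(CCO[Si](CC)(CC)CC)=C(CO[Si](C(C)C)(C(C)C)C(C)C)CC(OC)=C1
F5 | step 11 | 4-nitrobenzoate of alcohol 23 | COC(C)(C)C[C@H](OC(=O)c2ccc(cc2)[N+](=O)[O-])C[C@]1(C)C(CCO[Si](CC)(CC)CC)=C(CO[Si](C(C)C)(C(C)C)C(C)C)CC(OC)=C1
A1 | direct plan | 4-methyl-2-(trimethylsilyloxy)penta-1,3-diene | C=C(O[Si](C)(C)C)C=C(C)C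
A2 | direct plan | (5S)-5-[(1S,2R,5S)-menthyloxy]-4-methylfuran-2(5H)-one | C[C@H]1CC[C@@H]([C@H](C1)O[C@H]2OC(=O)C=C2C)C(C)C
A3 | direct plan | (3S,3aS,5S,7aR)-3-menthyloxy-3a,7,7-trimethyloctahydro-2-benzofuran-1,5-diol (lactol acetal) | CC1(C)C[C@H](O)C[C@]2(C)[C@@H](O[C@H]3C[C@@H](C)CC[C@@H]3C(C)C)OC(O)[C@H]12
A4 | direct plan | tris(tert-butyldimethylsilyl) ether of 2α,6α-dihydroxy-8α-(hydroxymethyl)-4,4,10β-trimethyl-5βH-decalin-9-one | CC1(C)C[C@H](O[Si](C)(C)C(C)(C)C)C[C@]2(C)C(=O)[C@H](CO[Si](C)(C)C(C)(C)C)C[C@H](O[Si](C)(C)C(C)(C)C)[C@H]12
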